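**Plan**
1. Retrosynthetic cuts: the three ester C–O bonds (C9 with inversion); C12–O, C8–H and C7–C11 of the side chain, back to a C7 ketone; the C3 carbinol and C4=C5 alkene, back to a C3 silyl enol ether; then C1–C2 and C5–C6 of ring A in one operation; last C1=C6, C6–C7 and C9–C10 of ring B.
2. Forward order: chain C7–C10, then ring B as a cyclohexenone, then ring A by intermolecular Diels–Alder union with a 2-siloxydiene, then the C11–C13 side chain on C7, then the C3 oxidation level and the esters.
3. Enabling feature: in ring A (C1–C6) the four-carbon unit C2–C3(O)–C4(CH3)–C5 is a 2-siloxy-3-methylbuta-1,3-diene in disguise. Its two ends join C1 and C6 of ring B, which lie next to C7, a carbon that can be a ketone before it becomes the exocyclic alkene carbon.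
4. Stereochemistry: C9 and C10 come from one reagent-controlled anti-crotylation; C1 and C6 from the Diels–Alder face opposite to both ring B substituents; C3 from convex-face hydride delivery; the C7=C11 geometry from an s-cis 1,4-hydroboration. C9 is carried in the cis (non-target) configuration as a control element and inverted by the final Mitsunobu acetylation.

Key step: step 9

Remarks: Locants follow cadinane numbering, which coincides with bicyclo[4.4.0]decane numbering: ring A = C1–C6 (C15 methyl on C4), ring B = C1, C6, C7–C10 (C14 methyl on C10), C11 on C7 carries C12 (CH2O) and C13 (CH3). In every bicyclic compound H1 and H6 are cis; 7(11)E means that C12 lies on the C8 side. The target is (1S,3R,6S,9R,10R,7(11)E)-3,9-diacetoxycadina-4,7(11)-dien-12-yl formate. Compounds 1 and 10 and all reagents are taken to be commercial.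

**Route**

Step 1
Reactants: 1 3-[(tert-butyldimethylsilyl)oxy]propanal
Product: 3 (3S,4R)-1-[(tert-butyldimethylsilyl)oxy]-4-methylhex-5-en-3-ol, via diisopinocampheylborinate ester 2 (not isolated)
Conditions: (E)-but-2-ene, KOt-Bu, n-BuLi, THF, −78 to −45 °C; (+)-Ipc2BOMe (from (−)-α-pinene), −78 °C; BF3·OEt2, then 1, −78 °C; NaOH, H2O2, 0 °C to rt
Reagents that add atoms: (E)-but-2-ene C/C=C/C; (+)-B-methoxydiisopinocampheylborane COB([C@H]1C[C@H]2C[C@@H]([C@@H]1C)C2(C)C)[C@H]1C[C@H]2C[C@@H]([C@@H]1C)C2(C)C (boron retained only in 2)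
Why: Brown asymmetric crotylboration through a closed chair transition state, in which the E-crotyl geometry gives the 3,4-anti relationship and the (−)-α-pinene-derived isopinocampheyl groups direct attack to the re face of the aldehyde, setting C9 (S) and C10 (R).

Step 2
Reactants: 3 (3S,4R)-1-[(tert-butyldimethylsilyl)oxy]-4-methylhex-5-en-3-ol
Product: 4 (3S,4R)-1,3-bis[(tert-butyldimethylsilyl)oxy]-4-methylhex-5-ene
Conditions: TBSOTf, 2,6-lutidine, CH2Cl2, −78 to 0 °C
Reagents that add atoms: tert-butyldimethylsilyl trifluoromethanesulfonate CC(C)(C)[Si](C)(C)OS(=O)(=O)C(F)(F)F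
Why: Standard silylation of a secondary alcohol with a silyl triflate and a hindered pyridine base, touching no stereocentre.

Step 3
Reactants: 4 (3S,4R)-1,3-bis[(tert-butyldimethylsilyl)oxy]-4-methylhex-5-ene
Product: 5 (3S,4R)-3-[(tert-butyldimethylsilyl)oxy]-4-methylhex-5-en-1-ol
Conditions: HF·pyridine, pyridine, THF, 0 °C
Reagents that add atoms: none
Why: Chemoselective desilylation, since buffered HF·pyridine should cleave the unhindered primary silyl ether much faster than the secondary one next to the C10 methine.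

Step 4
Reactants: 5 (3S,4R)-3-[(tert-butyldimethylsilyl)oxy]-4-methylhex-5-en-1-ol
Product: 6 (3S,4R)-3-[(tert-butyldimethylsilyl)oxy]-4-methylhex-5-enal
Conditions: Dess–Martin periodinane, NaHCO3, CH2Cl2, 0 °C to rt
Reagents that add atoms: none
Why: Dess–Martin oxidation of the primary alcohol under buffered, non-basic conditions that should not eliminate the β-siloxy group.

Step 5
Reactants: 6 (3S,4R)-3-[(tert-butyldimethylsilyl)oxy]-4-methylhex-5-enal
Product: 7 (5S,6R)-5-[(tert-butyldimethylsilyl)oxy]-6-methylocta-1,7-dien-3-ol (both C3 epimers)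
Conditions: CH2=CHMgBr, THF, −78 °C; aq NH4Cl
Reagents that add atoms: vinylmagnesium bromide C=C[Mg]Br
Why: Grignard 1,2-addition to the aldehyde, the new carbinol centre being irrelevant because it is oxidised in step 7.

Step 6
Reactants: 7 (5S,6R)-5-[(tert-butyldimethylsilyl)oxy]-6-methylocta-1,7-dien-3-ol
Product: 8 (4R,5S)-5-[(tert-butyldimethylsilyl)oxy]-4-methylcyclohex-2-en-1-ol (both C1 epimers)
Conditions: second-generation Grubbs catalyst RuCl2(=CHPh)(PCy3)(H2IMes) (3 mol %), CH2Cl2, 40 °C
Reagents that add atoms: none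
Why: Ring-closing olefin metathesis of the two terminal vinyl groups should close six-membered ring B (forming C1=C6) with loss of ethene and without touching the stereocentres.

Step 7
Reactants: 8 (4R,5S)-5-[(tert-butyldimethylsilyl)oxy]-4-methylcyclohex-2-en-1-ol
Product: 9 (4R,5S)-5-[(tert-butyldimethylsilyl)oxy]-4-methylcyclohex-2-en-1-one (methyl and siloxy group cis)
Conditions: Dess–Martin periodinane, NaHCO3, CH2Cl2, 0 °C
Reagents that add atoms: none
Why: Dess–Martin oxidation of the allylic alcohol gives the enone under neutral conditions, avoiding base that could eliminate the β-siloxy group and aromatise the ring.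

Step 8
Reactants: 10 3-methylbut-3-en-2-one
Product: 11 tert-butyldimethyl[(3-methylbuta-1,3-dien-2-yl)oxy]silane
Conditions: TBSOTf, Et3N, Et2O, 0 °C
Reagents that add atoms: tert-butyldimethylsilyl trifluoromethanesulfonate CC(C)(C)[Si](C)(C)OS(=O)(=O)C(F)(F)F
Why: Soft enolisation and O-silylation of the methyl ketone, whose acetyl methyl is the only enolisable position, gives the 2-siloxydiene.

Step 9
Reactants: 9 (4R,5S)-5-[(tert-butyldimethylsilyl)oxy]-4-methylcyclohex-2-en-1-one; 11 tert-butyldimethyl[(3-methylbuta-1,3-dien-2-yl)oxy]silane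
Product: 12 (1R,6R,9S,10R)-3,9-bis[(tert-butyldimethylsilyl)oxy]-4,10-dimethylbicyclo[4.4.0]dec-3-en-7-one (cis-fused)
Conditions: HNTf2 (10 mol %), 11 (1.5 equiv), CH2Cl2, −78 to −40 °C; Et3N quench
Reagents that add atoms: none
Why: Enone 9, activated at its C7 carbonyl by the silyl triflimide formed from HNTf2 and 11, should undergo a concerted but asynchronous [4+2] cycloaddition (in the limit a Mukaiyama–Michael addition followed by closure of the C7 silyl enol ether onto the siloxy-stabilised cation), in which the CH2 terminus next to the siloxy carbon of 11 bonds to the β-carbon C1 and the other CH2 terminus to the α-carbon C6. The closest known reaction type is the triflimide- or aluminium-Lewis-acid-catalysed Diels–Alder reaction of 2-siloxy-1,3-dienes with cyclohex-2-enones. Ring A is the only ring closed, as a six-membered carbocycle by intermolecular [4+2] annulation onto ring B, suprafacial on both partners, so the ring fusion must be cis. The two new stereocentres C1 and C6 are set together by the enone face that the diene attacks: the C10 methyl (pseudoaxial in the reactive half-chair) and the C9 siloxy group lie on one face, so the diene adds to the other, which is also the axial trajectory at C1. The regioselectivity needed (C2 to C1, C5 to C6) is secured by the matched polarisation of the 2-siloxydiene (largest HOMO coefficient at C2) and the enone (largest LUMO coefficient at C1), and endo/exo orientation is irrelevant because both diene termini are unsubstituted. The C9 oxygen is placed cis to the methyl group on purpose, because a trans substituent would oppose the methyl group in face control, and the resulting C3 silyl enol ether keeps C3 masked until step 13.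

Step 10
Reactants: 12 (1R,6R,9S,10R)-3,9-bis[(tert-butyldimethylsilyl)oxy]-4,10-dimethylbicyclo[4.4.0]dec-3-en-7-one
Product: 14 (1R,6R,9R,10R)-3,9-bis[(tert-butyldimethylsilyl)oxy]-4,10-dimethylbicyclo[4.4.0]deca-3,7-dien-7-yl trifluoromethanesulfonate, via lithium enolate 13 (not isolated)
Conditions: LiN(SiMe3)2, THF, −78 °C; N-(5-chloropyridin-2-yl)bis(trifluoromethanesulfonyl)imide (Comins' reagent), −78 °C
Reagents that add atoms: Comins' reagent FC(F)(F)S(=O)(=O)N(c1ccc(Cl)cn1)S(=O)(=O)C(F)(F)F; lithium bis(trimethylsilyl)amide [Li]N([Si](C)(C)C)[Si](C)(C)C (lithium retained only in 13)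
Why: Kinetic deprotonation at the less hindered C8 methylene, not the C6 ring-fusion methine, followed by O-triflation of the enolate (enol triflate formation), with the low temperature and the lithium counter-ion keeping β-elimination of the C9 siloxy group slow.

Step 11
Reactants: 14 (1R,6R,9R,10R)-3,9-bis[(tert-butyldimethylsilyl)oxy]-4,10-dimethylbicyclo[4.4.0]deca-3,7-dien-7-yl trifluoromethanesulfonate
Product: 15 (1S,6R,9R,10R)-3,9-bis[(tert-butyldimethylsilyl)oxy]-4,10-dimethyl-7-(prop-1-en-2-yl)bicyclo[4.4.0]deca-3,7-diene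
Conditions: isopropenylboronic acid pinacol ester, PdCl2(dppf) (5 mol %), K3PO4, dioxane/H2O, 60 °C
Reagents that add atoms: isopropenylboronic acid pinacol ester CC(=C)B1OC(C)(C)C(C)(C)O1
Why: Suzuki–Miyaura coupling of the alkenyl triflate with an alkenylboronate should give the C8=C7–C11=C12 diene with the C7=C8 bond in place.

Step 12
Reactants: 15 (1S,6R,9R,10R)-3,9-bis[(tert-butyldimethylsilyl)oxy]-4,10-dimethyl-7-(prop-1-en-2-yl)bicyclo[4.4.0]deca-3,7-diene
Product: 17 (1S,6R,9S,10R,7(11)E)-3,9-bis[(tert-butyldimethylsilyl)oxy]cadina-3,7(11)-dien-12-ol, via allylboronate 16 (not isolated)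
Conditions: Ni(cod)2 (5 mol %), PCy3 (5 mol %), pinacolborane, toluene, rt; then NaOH, H2O2, THF, 0 °C
Reagents that add atoms: pinacolborane [H]B1OC(C)(C)C(C)(C)O1 (supplies H at C8 and the boryl group of 16); hydrogen peroxide OO (supplies the C12 oxygen)
Why: Nickel-catalysed 1,4-hydroboration of the 1,3-diene, which binds zerovalent nickel in its s-cis form so that hydrogen goes to C8 and boron to the unsubstituted terminus C12, leaving C8 and C12 cis on the new tetrasubstituted C7=C11 alkene (the 7(11)E geometry of the target), followed by oxidation of the allylboronate without allylic shift.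

Step 13
Reactants: 17 (1S,6R,9S,10R,7(11)E)-3,9-bis[(tert-butyldimethylsilyl)oxy]cadina-3,7(11)-dien-12-ol
Product: 18 (1S,6S,9S,10R,7(11)E)-9-[(tert-butyldimethylsilyl)oxy]-12-hydroxycadina-4,7(11)-dien-3-one
Conditions: Pd(OAc)2 (1.1 equiv), MeCN, rt
Reagents that add atoms: none
Why: Saegusa–Ito oxidation, in which the regiodefined silyl enol ether gives a palladium enolate at C4 and syn β-hydride elimination toward C5 gives the endocyclic α-methyl enone, the usual outcome for enol ethers of 2-methylcyclohexanones.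

Step 14
Reactants: 18 (1S,6S,9S,10R,7(11)E)-9-[(tert-butyldimethylsilyl)oxy]-12-hydroxycadina-4,7(11)-dien-3-one
Product: 19 (1S,3R,6S,9S,10R,7(11)E)-9-[(tert-butyldimethylsilyl)oxy]cadina-4,7(11)-diene-3,12-diol
Conditions: i-Bu2AlH, CH2Cl2, −78 °C; aq potassium sodium tartrate
Reagents that add atoms: none
Why: 1,2-Reduction of the enone with a bulky aluminium hydride, for which the ring B chair (fixed by allylic strain about the exocyclic alkene, with C5 axial on it) places C10 syn-axial over the concave face of the C3 carbonyl, so hydride should arrive from the convex face and give the 3R alcohol cis to C10.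

Step 15
Reactants: 19 (1S,3R,6S,9S,10R,7(11)E)-9-[(tert-butyldimethylsilyl)oxy]cadina-4,7(11)-diene-3,12-diol
Product: 20 (1S,3R,6S,9S,10R,7(11)E)-9-[(tert-butyldimethylsilyl)oxy]-3-hydroxycadina-4,7(11)-dien-12-yl formate
Conditions: 2,2,2-trifluoroethyl formate (3 equiv), THF, 50 °C
Reagents that add atoms: 2,2,2-trifluoroethyl formate O=COCC(F)(F)F
Why: Chemoselective O-formylation by transesterification with an activated formate, in which the unhindered primary allylic C12 hydroxyl should react far faster than the pseudoaxial secondary C3 hydroxyl.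

Step 16
Reactants: 20 (1S,3R,6S,9S,10R,7(11)E)-9-[(tert-butyldimethylsilyl)oxy]-3-hydroxycadina-4,7(11)-dien-12-yl formate
Product: 21 (1S,3R,6S,9S,10R,7(11)E)-3-acetoxy-9-[(tert-butyldimethylsilyl)oxy]cadina-4,7(11)-dien-12-yl formate
Conditions: Ac2O, pyridine, DMAP (cat.), CH2Cl2, 0 °C to rt
Reagents that add atoms: acetic anhydride CC(=O)OC(C)=O
Why: DMAP-catalysed acetylation of the secondary allylic alcohol with retention at C3 under anhydrous conditions that the formate should survive.

Step 17
Reactants: 21 (1S,3R,6S,9S,10R,7(11)E)-3-acetoxy-9-[(tert-butyldimethylsilyl)oxy]cadina-4,7(11)-dien-12-yl formate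
Product: 22 (1S,3R,6S,9S,10R,7(11)E)-3-acetoxy-9-hydroxycadina-4,7(11)-dien-12-yl formate
Conditions: HF·pyridine, pyridine, THF, 0 °C to rt
Reagents that add atoms: none
Why: Fluoride-mediated cleavage of the secondary silyl ether under buffered conditions that should leave the formate and the allylic acetate intact.

Step 18
Reactants: 22 (1S,3R,6S,9S,10R,7(11)E)-3-acetoxy-9-hydroxycadina-4,7(11)-dien-12-yl formate
Product: 23 (1S,3R,6S,9R,10R,7(11)E)-3,9-diacetoxycadina-4,7(11)-dien-12-yl formate
Conditions: AcOH, PPh3, DIAD, toluene, 0 °C to rt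
Reagents that add atoms: acetic acid CC(=O)O
Why: Mitsunobu esterification, in which the axial C9 alcohol is activated as its alkoxyphosphonium ion and displaced by acetate in an SN2 process with inversion, giving the equatorial 9R acetate trans to the C10 methyl.

**Compound list**
1 | 3-[(tert-butyldimethylsilyl)oxy]propanal | CC(C)(C)[Si](C)(C)OCCC=O | starting material
2 | diisopinocampheylborinate ester of 3 | C=C[C@@H](C)[C@@H](OB([C@H]1C[C@H]2C[C@@H]([C@@H]1C)C2(C)C)[C@H]1C[C@H]2C[C@@H]([C@@H]1C)C2(C)C)CCO[Si](C)(C)C(C)(C)C | intermediate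
3 | (3S,4R)-1-[(tert-butyldimethylsilyl)oxy]-4-methylhex-5-en-3-ol | C=C[C@@H](C)[C@@H](O)CCO[Si](C)(C)C(C)(C)C | intermediate
4 | (3S,4R)-1,3-bis[(tert-butyldimethylsilyl)oxy]-4-methylhex-5-ene | C=C[C@@H](C)[C@@H](O[Si](C)(C)C(C)(C)C)CCO[Si](C)(C)C(C)(C)C | intermediate
5 | (3S,4R)-3-[(tert-butyldimethylsilyl)oxy]-4-methylhex-5-en-1-ol | C=C[C@@H](C)[C@@H](O[Si](C)(C)C(C)(C)C)CCO | intermediate
6 | (3S,4R)-3-[(tert-butyldimethylsilyl)oxy]-4-methylhex-5-enal | C=C[C@@H](C)[C@@H](O[Si](C)(C)C(C)(C)C)CC=O | intermediate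
7 | (5S,6R)-5-[(tert-butyldimethylsilyl)oxy]-6-methylocta-1,7-dien-3-ol | C=C[C@@H](C)[C@@H](O[Si](C)(C)C(C)(C)C)CC(O)C=C | intermediate
8 | (4R,5S)-5-[(tert-butyldimethylsilyl)oxy]-4-methylcyclohex-2-en-1-ol | OC1C=C[C@@H](C)[C@@H](O[Si](C)(C)C(C)(C)C)C1 | intermediate
9 | (4R,5S)-5-[(tert-butyldimethylsilyl)oxy]-4-methylcyclohex-2-en-1-one | O=C1C=C[C@@H](C)[C@@H](O[Si](C)(C)C(C)(C)C)C1 | intermediate
10 | 3-methylbut-3-en-2-one | CC(=O)C(C)=C | starting material
11 | tert-butyldimethyl[(3-methylbuta-1,3-dien-2-yl)oxy]silane | C=C(C)C(=C)O[Si](C)(C)C(C)(C)C | intermediate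
12 | (1R,6R,9S,10R)-3,9-bis[(tert-butyldimethylsilyl)oxy]-4,10-dimethylbicyclo[4.4.0]dec-3-en-7-one | CC1=C(O[Si](C)(C)C(C)(C)C)C[C@@H]2[C@@H](C)[C@@H](O[Si](C)(C)C(C)(C)C)CC(=O)[C@@H]2C1 | intermediate
13 | lithium C7=C8 enolate of 12 | CC1=C(O[Si](C)(C)C(C)(C)C)C[C@@H]2[C@@H](C)[C@@H](O[Si](C)(C)C(C)(C)C)C=C(O[Li])[C@@H]2C1 | intermediate
14 | (1R,6R,9R,10R)-3,9-bis[(tert-butyldimethylsilyl)oxy]-4,10-dimethylbicyclo[4.4.0]deca-3,7-dien-7-yl trifluoromethanesulfonate | CC1=C(O[Si](C)(C)C(C)(C)C)C[C@@H]2[C@@H](C)[C@@H](O[Si](C)(C)C(C)(C)C)C=C(OS(=O)(=O)C(F)(F)F)[C@@H]2C1 | intermediate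
15 | (1S,6R,9R,10R)-3,9-bis[(tert-butyldimethylsilyl)oxy]-4,10-dimethyl-7-(prop-1-en-2-yl)bicyclo[4.4.0]deca-3,7-diene | CC1=C(O[Si](C)(C)C(C)(C)C)C[C@@H]2[C@@H](C)[C@@H](O[Si](C)(C)C(C)(C)C)C=C(C(C)=C)[C@@H]2C1 | intermediate
16 | (1S,6R,9S,10R,7(11)E)-3,9-bis[(tert-butyldimethylsilyl)oxy]-12-(4,4,5,5-tetramethyl-1,3,2-dioxaborolan-2-yl)cadina-3,7(11)-diene | CC1=C(O[Si](C)(C)C(C)(C)C)C[C@@H]2[C@@H](C)[C@@H](O[Si](C)(C)C(C)(C)C)C/C(=C(/C)CB3OC(C)(C)C(C)(C)O3)[C@@H]2C1 | intermediate
17 | (1S,6R,9S,10R,7(11)E)-3,9-bis[(tert-butyldimethylsilyl)oxy]cadina-3,7(11)-dien-12-ol | CC1=C(O[Si](C)(C)C(C)(C)C)C[C@@H]2[C@@H](C)[C@@H](O[Si](C)(C)C(C)(C)C)C/C(=C(/C)CO)[C@@H]2C1 | intermediate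
18 | (1S,6S,9S,10R,7(11)E)-9-[(tert-butyldimethylsilyl)oxy]-12-hydroxycadina-4,7(11)-dien-3-one | O=C1C[C@@H]2[C@@H](C)[C@@H](O[Si](C)(C)C(C)(C)C)C/C(=C(/C)CO)[C@@H]2C=C1C | intermediate
19 | (1S,3R,6S,9S,10R,7(11)E)-9-[(tert-butyldimethylsilyl)oxy]cadina-4,7(11)-diene-3,12-diol | O[C@@H]1C[C@@H]2[C@@H](C)[C@@H](O[Si](C)(C)C(C)(C)C)C/C(=C(/C)CO)[C@@H]2C=C1C | intermediate
20 | (1S,3R,6S,9S,10R,7(11)E)-9-[(tert-butyldimethylsilyl)oxy]-3-hydroxycadina-4,7(11)-dien-12-yl formate | O[C@@H]1C[C@@H]2[C@@H](C)[C@@H](O[Si](C)(C)C(C)(C)C)C/C(=C(/C)COC=O)[C@@H]2C=C1C | intermediate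
21 | (1S,3R,6S,9S,10R,7(11)E)-3-acetoxy-9-[(tert-butyldimethylsilyl)oxy]cadina-4,7(11)-dien-12-yl formate | CC(=O)O[C@@H]1C[C@@H]2[C@@H](C)[C@@H](O[Si](C)(C)C(C)(C)C)C/C(=C(/C)COC=O)[C@@H]2C=C1C | intermediate
22 | (1S,3R,6S,9S,10R,7(11)E)-3-acetoxy-9-hydroxycadina-4,7(11)-dien-12-yl formate | CC(=O)O[C@@H]1C[C@@H]2[C@@H](C)[C@@H](O)C/C(=C(/C)COC=O)[C@@H]2C=C1C | intermediate
23 | (1S,3R,6S,9R,10R,7(11)E)-3,9-diacetoxycadina-4,7(11)-dien-12-yl formate | CC(=O)O[C@@H]1C[C@@H]2[C@@H](C)[C@H](OC(C)=O)C/C(=C(/C)COC=O)[C@@H]2C=C1C | target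

**Totals**
Total step count: 18. Longest linear sequence: 17 steps (steps 1–7 and 9–18).

**Steps most likely to fail**

Step 12. The hindered, trisubstituted diene may bind nickel poorly, or take up H–B in 1,2-fashion or with boron at C8, eroding regio- and geometric control. The fallback sets out from ketone 12. Addition of the organocerium reagent made from CH2=C(CH3)MgBr and CeCl3 (THF, −78 °C) should give the C7 tertiary allylic alcohol, (1R,6R,9S,10R)-3,9-bis[(tert-butyldimethylsilyl)oxy]-4,10-dimethyl-7-(prop-1-en-2-yl)bicyclo[4.4.0]dec-3-en-7-ol F1. A 1,3-transposition of this allylic alcohol catalysed by Ph3SiOReO3 (Et2O, −50 to 0 °C) should then give the primary allylic alcohol together with its geometric isomer, the 7(11)Z alcohol F2, which is removed by chromatography. The fallback comes back to the route at 17.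

Step 10. The C7–C8 enolate may lose the C9 siloxy group by β-elimination, or enolisation may occur toward C6. The fallback sets out from ketone 12 and avoids any enolate. Condensation with p-toluenesulfonyl hydrazide (THF, rt) should give the N-tosylhydrazone F3. Palladium-catalysed coupling of F3 with 2-bromopropene (Pd2(dba)3, XPhos, LiOt-Bu, dioxane, 90 °C; Barluenga coupling through a palladium carbene, migratory insertion and β-hydride loss from the C8 methylene) should give the diene directly. The fallback comes back to the route at 15.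

Step 18. The activated axial C9 oxygen may be lost by elimination toward C8, giving a conjugated diene, faster than acetate substitutes it. The fallback sets out from alcohol 22 and replaces substitution by oxidation and reduction. Dess–Martin oxidation (NaHCO3, CH2Cl2, 0 °C) should give the C9 ketone F4. Reduction with Zn(BH4)2 (Et2O, −20 °C) should deliver hydride along the axial direction and give the equatorial 9R alcohol F5 without touching the formate. Acetylation (Ac2O, pyridine, DMAP) then comes back to the route at 23.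

**Further compounds**
F1 | step 12 | (1R,6R,9S,10R)-3,9-bis[(tert-butyldimethylsilyl)oxy]-4,10-dimethyl-7-(prop-1-en-2-yl)bicyclo[4.4.0]dec-3-en-7-ol | CC1=C(O[Si](C)(C)C(C)(C)C)C[C@@H]2[C@@H](C)[C@@H](O[Si](C)(C)C(C)(C)C)CC(O)(C(C)=C)[C@@H]2C1
F2 | step 12 | (1S,6R,9S,10R,7(11)Z)-3,9-bis[(tert-butyldimethylsilyl)oxy]cadina-3,7(11)-dien-12-ol | CC1=C(O[Si](C)(C)C(C)(C)C)C[C@@H]2[C@@H](C)[C@@H](O[Si](C)(C)C(C)(C)C)C/C(=C(\C)CO)[C@@H]2C1
F3 | step 10 | N-tosylhydrazone of 12 at C7 | CC1=C(O[Si](C)(C)C(C)(C)C)C[C@@H]2[C@@H](C)[C@@H](O[Si](C)(C)C(C)(C)C)CC(=NNS(=O)(=O)c3ccc(C)cc3)[C@@H]2C1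
F4 | step 18 | (1S,3R,6S,10R,7(11)E)-3-acetoxy-9-oxocadina-4,7(11)-dien-12-yl formate | CC(=O)O[C@@H]1C[C@@H]2[C@@H](C)C(=O)C/C(=C(/C)COC=O)[C@@H]2C=C1C
F5 | step 18 | (1S,3R,6S,9R,10R,7(11)E)-3-acetoxy-9-hydroxycadina-4,7(11)-dien-12-yl formate | CC(=O)O[C@@H]1C[C@@H]2[C@@H](C)[C@H](O)C/C(=C(/C)COC=O)[C@@H]2C=C1C
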